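**Plan**

Numbering: ring B is C1 (bears the 3,4-dimethoxyphenyl group), C2 (C9H2OH), C3 (C10H2OH), C4, C4a, C8a. Ring A is C4a–C5–C6–C7–C8–C8a with methoxy groups on C6, C7 and C8.
Cuts: the diol is traced back to the γ-lactone C2–C9(=O)–O–C10–C3. Then C1–C8a and C2–C3 are cut in one operation, and finally the ester bond C9–O and the aryl–alkyne bond C4–C4a.
Enabling feature: C1–C8a and C2–C3 face each other across ring B, and the C3=C4 alkene beside ring A is what remains of an arylalkyne. C9 and C10 sit on adjacent ring atoms and can be joined as an ester, and C4a of the 3,4,5-trimethoxyphenyl ring has two identical ortho carbons, so ring A can be annulated in only one way.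
Forward: Sonogashira coupling and esterification join three commercial pieces into a linear enyne ester. One thermal [4+2] step closes ring B and the lactone together, and hydride reduction opens the lactone to the diol.
Stereochemistry: the trans C1/C2 relationship is copied from the (E)-alkene in the cycloaddition. The absolute (1R,2S) configuration comes from resolution of the racemic diol through its bis-(1S)-camphanate.

Key step: step 3

Remark: the enyne ester carries no stereogenic element, so the allene intermediate, the cycloadduct and the derived diol are racemates; each is drawn as the enantiomer that leads to the target.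

**Step 1**
Reactants: 1 5-iodo-1,2,3-trimethoxybenzene; 2 propargyl alcohol (prop-2-yn-1-ol)
Product: 3 3-(3,4,5-trimethoxyphenyl)prop-2-yn-1-ol
Conditions: PdCl2(PPh3)2 (2 mol %), CuI (4 mol %), Et3N, THF, degassed, rt to 45 °C
Reagents that add atoms: none
Why: Sonogashira coupling, in which the aryl iodide adds readily to zerovalent palladium even on this electron-rich ring and the free primary alcohol is tolerated, so the C4–C4a bond should form without protection.

**Step 2**
Reactants: 3 3-(3,4,5-trimethoxyphenyl)prop-2-yn-1-ol; 4 (E)-3,4-dimethoxycinnamic acid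
Product: 5 3-(3,4,5-trimethoxyphenyl)prop-2-yn-1-yl (E)-3-(3,4-dimethoxyphenyl)acrylate
Conditions: DCC (1.1 equiv), DMAP (10 mol %), CH2Cl2, 0 °C to rt
Reagents that add atoms: none
Why: Steglich esterification, in which carbodiimide activation with DMAP as acyl-transfer catalyst joins the acid and the propargylic alcohol under neutral conditions that leave the alkyne and the (E)-geometry untouched.

**Step 3**
Reactants: 5 3-(3,4,5-trimethoxyphenyl)prop-2-yn-1-yl (E)-3-(3,4-dimethoxyphenyl)acrylate
Product: 7 rac-(9R,9aS)-9-(3,4-dimethoxyphenyl)-6,7,8-trimethoxy-9,9a-dihydronaphtho[2,3-c]furan-1(3H)-one (1,2-trans γ-lactone; carbonyl carbon C9 on C2), via cyclic allene 6 (not isolated)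
Conditions: BHT (1 equiv), degassed PhCN (0.01 M), 180 °C, sealed tube, Ar, exclusion of light
Reagents that add atoms: none
Why: Thermal intramolecular dehydro-Diels–Alder reaction: the arenyne C8a=C4a–C4≡C3 of 5 acts as the 4π partner and adds suprafacially, in a concerted but asynchronous [4+2] event, to the cinnamate C1=C2 bond, forming C2–C3 and C1–C8a and giving the strained isoaromatic cyclic allene 6; its C8a hydrogen is then passed to the central allene carbon C4 through BHT as a hydrogen relay (a net 1,3-transfer, not a concerted sigmatropic shift), which restores ring A and leaves the C3=C4 alkene. The closest known reactions are the thermal cyclisations of 3-arylpropargyl arylpropiolates to arylnaphthalene lactones, where the same arenyne unit is the diene and an isoaromatic allene is passed, and the intramolecular enyne–alkene cycloadditions that run through 1,2-cyclohexadienes. Ring B closes as the six-membered ring of the cycloaddition itself, and the γ-lactone closes at the same moment as a five-membered ring (5-exo at both π bonds) because the three-atom tether C9(=O)–O–C10 links C2 to C3. C1 and C2 are fixed relative to each other by the (E)-geometry of the alkene, which suprafacial addition translates into the trans arrangement of aryl group and carbonyl carbon, while nothing controls the absolute sense (7 is racemic) and the transient C8a centre disappears on rearomatisation. The step needs periselectivity against the mode in which the styrene unit of the cinnamate is the diene and the alkyne the 2π partner: the wanted mode joins the ring A ortho carbon, activated by one ortho and one para methoxy group, to the electrophilic β-carbon C1 and the enolate-like C2 to the allenyl-cation-like C3 (matched polarity at both new bonds, favoured further by the polar solvent, which also raises the share of the reactive ester rotamer), whereas the unwanted mode has to bond the unactivated alkyne carbon C4 to the other ring and finds no comparable donor–acceptor match. Regiochemistry on ring A is no issue because both ortho carbons are equivalent, and the oxygen-free, base-free medium guards against dehydrogenation to the naphthalene and against migration of C3=C4 into conjugation with the lactone.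

**Step 4**
Reactants: 7 rac-(9R,9aS)-9-(3,4-dimethoxyphenyl)-6,7,8-trimethoxy-9,9a-dihydronaphtho[2,3-c]furan-1(3H)-one
Product: 8 rac-[(1R,2S)-1-(3,4-dimethoxyphenyl)-6,7,8-trimethoxy-1,2-dihydronaphthalene-2,3-diyl]dimethanol
Conditions: LiAlH4 (1.5 equiv), THF, −20 to 0 °C; aqueous work-up
Reagents that add atoms: none
Why: Lactone-to-diol reduction with a nucleophilic aluminium hydride, in which hydride addition to the carbonyl at low temperature should be much faster than deprotonation at C2 or alkoxide-directed hydroalumination of C3=C4, so both stereocentres and the alkene position are kept.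

**Step 5**
Reactants: 8 rac-[(1R,2S)-1-(3,4-dimethoxyphenyl)-6,7,8-trimethoxy-1,2-dihydronaphthalene-2,3-diyl]dimethanol
Product: 9 [(1R,2S)-1-(3,4-dimethoxyphenyl)-6,7,8-trimethoxy-1,2-dihydronaphthalene-2,3-diyl]bis(methylene) bis[(1S,4R)-4,7,7-trimethyl-3-oxo-2-oxabicyclo[2.2.1]heptane-1-carboxylate] (single diastereomer)
Conditions: (1S)-(−)-camphanic chloride (2.5 equiv), Et3N, DMAP (cat.), CH2Cl2, 0 °C to rt; then fractional crystallisation or SiO2 chromatography of the two diastereomers
Reagents that add atoms: (1S)-(−)-camphanic chloride, ClC(=O)[C@@]12CC[C@@](C)(C(=O)O1)C2(C)C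
Why: Classical resolution through covalent diastereomers, in which DMAP-catalysed acylation of both primary alcohols with an enantiopure acid chloride turns the enantiomers of 8 into two separable, usually crystalline bis-esters, and an X-ray structure with the camphanoyl units as internal reference should identify the (1R,2S) isomer.

**Step 6**
Reactants: 9 bis-(1S)-camphanate of the (1R,2S)-diol
Product: 10 [(1R,2S)-1-(3,4-dimethoxyphenyl)-3-(hydroxymethyl)-6,7,8-trimethoxy-1,2-dihydronaphthalen-2-yl]methanol (CNP0274357.1)
Conditions: K2CO3 (0.2 equiv), MeOH/THF, rt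
Reagents that add atoms: none
Why: Carbonate-catalysed transesterification (methanolysis) cleaves the two primary esters, and because the product has no carbonyl group next to C2 no C–H at C1 or C2 is acidic enough to epimerise.

**Compound list**

1 | 5-iodo-1,2,3-trimethoxybenzene | COc1cc(I)cc(OC)c1OC | starting material
2 | propargyl alcohol | C#CCO | starting material
3 | 3-(3,4,5-trimethoxyphenyl)prop-2-yn-1-ol | COc1cc(C#CCO)cc(OC)c1OC | intermediate
4 | (E)-3,4-dimethoxycinnamic acid | COc1ccc(/C=C/C(=O)O)cc1OC | starting material
5 | 3-(3,4,5-trimethoxyphenyl)prop-2-yn-1-yl (E)-3-(3,4-dimethoxyphenyl)acrylate | COc1ccc(/C=C/C(=O)OCC#Cc2cc(OC)c(OC)c(OC)c2)cc1OC | intermediate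
6 | primary [4+2] adduct: cyclic allene C4a=C4=C3 with sp3 C8a–H, non-aromatic ring A (C5=C6, C7=C8), trans C1/C2 and fused γ-lactone; racemic; C8a configuration left open because it is erased | COc1ccc([C@@H]2C3C(OC)=C(OC)C(OC)=CC3=C=C4COC(=O)[C@@H]24)cc1OC | intermediate
7 | rac-(9R,9aS)-9-(3,4-dimethoxyphenyl)-6,7,8-trimethoxy-9,9a-dihydronaphtho[2,3-c]furan-1(3H)-one (required enantiomer drawn) | COc1ccc([C@@H]2c3c(cc(OC)c(OC)c3OC)C=C4COC(=O)[C@@H]24)cc1OC | intermediate
8 | rac-[(1R,2S)-1-(3,4-dimethoxyphenyl)-6,7,8-trimethoxy-1,2-dihydronaphthalene-2,3-diyl]dimethanol (required enantiomer drawn) | COc1ccc([C@@H]2c3c(cc(OC)c(OC)c3OC)C=C(CO)[C@H]2CO)cc1OC | intermediate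
9 | bis-(1S,4R)-camphanate of the (1R,2S)-diol | COc1ccc([C@@H]2c3c(cc(OC)c(OC)c3OC)C=C(COC(=O)[C@@]45CC[C@@](C)(C(=O)O4)C5(C)C)[C@H]2COC(=O)[C@@]67CC[C@@](C)(C(=O)O6)C7(C)C)cc1OC | intermediate
10 | [(1R,2S)-1-(3,4-dimethoxyphenyl)-3-(hydroxymethyl)-6,7,8-trimethoxy-1,2-dihydronaphthalen-2-yl]methanol | COc1ccc([C@@H]2c3c(cc(OC)c(OC)c3OC)C=C(CO)[C@H]2CO)cc1OC | target

**Step count**

Total step count: 6. Longest linear sequence: 6 (1 or 2 to 10).

**Steps most likely to fail**

**Step 3.**
- Risk: Periselectivity may be lost. The wanted mode has to pass a strained allene. The competing cycloaddition, with the cinnamate styrene unit as diene and the alkyne as 2π partner, leads to a strain-free adduct and would annulate the dimethoxyphenyl ring. A stepwise diradical course could also erode the trans relationship, and traces of oxygen could dehydrogenate ring B.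
- Fallback: This replaces the pericyclic closure by an ionic one and runs from 1 back to 8.
  - Mizoroki–Heck coupling of 1 with dimethyl itaconate (Pd(OAc)2, P(o-tol)3, Et3N, MeCN, 80 °C) gives dimethyl (E)-2-(3,4,5-trimethoxybenzylidene)succinate F1.
  - Stobbe condensation of F1 with 3,4-dimethoxybenzaldehyde (NaOMe, MeOH, reflux) gives the (E,E)-dibenzylidenesuccinic acid monomethyl ester F2.
  - F2 is methylated (MeI, K2CO3, DMF) to dimethyl (2E,3E)-2-(3,4-dimethoxybenzylidene)-3-(3,4,5-trimethoxybenzylidene)succinate F3.
  - TfOH in CH2Cl2 protonates the dimethoxybenzylidene ester unit. The C1 cation is best stabilised by the para-methoxy group of that ring, and it is captured in a Friedel–Crafts-type closure by the more nucleophilic ortho carbon of the trimethoxyphenyl ring. This gives dimethyl rac-trans-1-(3,4-dimethoxyphenyl)-6,7,8-trimethoxy-1,2-dihydronaphthalene-2,3-dicarboxylate F4.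
  - LiAlH4 in THF at 0 °C reduces F4 to 8.

**Step 5.**
- Risk: The two bis-esters may co-crystallise or co-elute, because the camphanoyl stereocentres lie far from C1 and C2.
- Fallback: This drops covalent derivatisation and runs from 8 directly to 10. The enantiomers of 8 are separated by preparative HPLC or SFC on an amylose tris(3,5-dimethylphenylcarbamate) stationary phase. The (1R,2S) enantiomer is assigned by comparing measured and calculated electronic circular dichroism. No new compound arises (F0).

**Step 4.**
- Risk: The basic aluminate may deprotonate C2, which would epimerise it or move C3=C4 into conjugation. The allylic alkoxide may also direct hydroalumination of the styrene-type alkene.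
- Fallback: This divides the reduction into two stages without a strongly basic hydride and runs from 7 back to 8. The electrophilic hydride i-Bu2AlH (1.1 equiv, CH2Cl2, −78 °C) stops at the lactol F5. The open hydroxy-aldehyde form of F5 is then reduced under Luche conditions (NaBH4, CeCl3·7H2O, MeOH, −20 °C) to 8.

**Further compounds**

F1 | step 3 | dimethyl (E)-2-(3,4,5-trimethoxybenzylidene)succinate | COC(=O)C/C(C(=O)OC)=C\c1cc(OC)c(OC)c(OC)c1
F2 | step 3 | (E)-4-(3,4-dimethoxyphenyl)-3-(methoxycarbonyl)-2-[(E)-3,4,5-trimethoxybenzylidene]but-3-enoic acid | COc1ccc(/C=C(C(=O)OC)\C(=C/c2cc(OC)c(OC)c(OC)c2)C(=O)O)cc1OC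
F3 | step 3 | dimethyl (2E,3E)-2-(3,4-dimethoxybenzylidene)-3-(3,4,5-trimethoxybenzylidene)succinate | COc1ccc(/C=C(C(=O)OC)\C(=C/c2cc(OC)c(OC)c(OC)c2)C(=O)OC)cc1OC
F4 | step 3 | dimethyl rac-trans-1-(3,4-dimethoxyphenyl)-6,7,8-trimethoxy-1,2-dihydronaphthalene-2,3-dicarboxylate (required enantiomer drawn) | COc1ccc([C@@H]2c3c(cc(OC)c(OC)c3OC)C=C(C(=O)OC)[C@H]2C(=O)OC)cc1OC
F0 | step 5 | none | none
F5 | step 4 | rac-trans-9-(3,4-dimethoxyphenyl)-6,7,8-trimethoxy-1,3,9,9a-tetrahydronaphtho[2,3-c]furan-1-ol (lactol, anomeric mixture) | COc1ccc([C@@H]2c3c(cc(OC)c(OC)c3OC)C=C4COC(O)[C@@H]24)cc1OC
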